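Ring atoms: C1 (bears CH2OAc), C2–C4, C5 (bears CH3), C6, C7, C8 (bears the side chain), C9 and C10 (carbinols). The ten-membered ring is closed last at C5–C6, where the sp2 carbon of the (E)-C4=C5 alkene meets the C6H2–C7H2 bridge to C8. An intramolecular B-alkyl Suzuki–Miyaura coupling achieves this in one operation: anti-Markovnikov hydroboration turns a vinyl group on C8 into the C7–C6–boron arm, which couples with an (E)-vinyl iodide at C5 with retention. The precursor is an open-chain iodotriene diol built from (R)-citronellal (C7, C8, side chain), dimethyl (S)-malate (C9, C10, C1, acetoxymethyl carbon; a temporary γ-lactone fixes C1=C2) and pent-3-yn-1-ol (C2–C5).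

Key step: step 12

Remark on labels: C11 is the side-chain stereocentre attached to C8.
Assumption: (R)-TRIP [(R)-3,3'-bis(2,4,6-triisopropylphenyl)-1,1'-binaphthyl-2,2'-diyl hydrogen phosphate] is taken as the acid enantiomer that directs the allyl group to the Re face of aldehyde 7, which is also the Felkin–Anh face; if the sense proved opposite, the (S)-acid would be used.

Step 1
Reactants: 1 (R)-citronellal
Product: 2 (4R)-4,8-dimethylnon-7-en-1-yne
Conditions: dimethyl (1-diazo-2-oxopropyl)phosphonate, K2CO3, MeOH, 0 °C to rt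
Reagents that add atoms: dimethyl (1-diazo-2-oxopropyl)phosphonate, CC(=O)C(=[N+]=[N-])P(=O)(OC)OC
Why: Seyferth–Gilbert homologation (Ohira–Bestmann variant) turns the aldehyde carbon (future C7) into an alkyne carbon and adds the future C6; the α-carbon is a CH2, so C11 is not at risk under the mild carbonate conditions.

Step 2
Reactants: 2 (4R)-4,8-dimethylnon-7-en-1-yne
Product: 3 2-[(1E,4R)-4,8-dimethylnona-1,7-dien-1-yl]-4,4,5,5-tetramethyl-1,3,2-dioxaborolane
Conditions: pinacolborane, Cp2Zr(H)Cl (cat.), Et3N (cat.), neat, 60 °C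
Reagents that add atoms: pinacolborane, CC1(C)OBOC1(C)C
Why: zirconium-catalysed syn hydroboration of a terminal alkyne places boron on the terminal carbon and should give only the (E)-alkenylboronate, the trisubstituted alkene being inert to pinacolborane.

Step 3
Reactants: 4 dimethyl (S)-malate
Product: 5 methyl (3S)-3,4-dihydroxybutanoate
Conditions: BH3·SMe2, NaBH4 (cat.), THF, 0 °C to rt; MeOH quench
Reagents that add atoms: none
Why: hydroxyl-directed borane reduction: the ester next to the free hydroxyl is reduced through a cyclic alkoxyborane while the remote ester survives, and the carbinol centre (future C10) is untouched.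

Step 4
Reactants: 5 methyl (3S)-3,4-dihydroxybutanoate
Product: 6 methyl (3S)-3,4-bis[(triethylsilyl)oxy]butanoate
Conditions: Et3SiCl, imidazole, DMF, 0 °C to rt
Reagents that add atoms: chlorotriethylsilane, CC[Si](Cl)(CC)CC
Why: standard silyl ether formation on both hydroxyls, fast enough to outrun lactonisation of the γ-hydroxy ester.

Step 5
Reactants: 6 methyl (3S)-3,4-bis[(triethylsilyl)oxy]butanoate
Product: 7 methyl (3S)-4-oxo-3-[(triethylsilyl)oxy]butanoate
Conditions: (COCl)2, DMSO, CH2Cl2, −78 to −30 °C; then Et3N, −78 °C to rt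
Reagents that add atoms: none
Why: Swern oxidation applied directly to the bis-silyl ether: the chlorosulfonium salt cleaves the less hindered primary triethylsilyl ether and oxidises it to the aldehyde, leaving the secondary silyl ether in place.

Step 6
Reactants: 3 2-[(1E,4R)-4,8-dimethylnona-1,7-dien-1-yl]-4,4,5,5-tetramethyl-1,3,2-dioxaborolane; 7 methyl (3S)-4-oxo-3-[(triethylsilyl)oxy]butanoate
Product: 10 (4S,5R)-5-[(3S,4R)-4,8-dimethylnona-1,7-dien-3-yl]-4-[(triethylsilyl)oxy]oxolan-2-one, via allylboronate 8 (not isolated), via hydroxy ester 9 (not isolated)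
Conditions: [Ir(cod)2]BF4 (cat.), PCy3 (cat.), (R)-TRIP (cat.), 1,2-dichloroethane, rt; then pyridinium p-toluenesulfonate (cat.), PhMe, 40 °C
Reagents that add atoms: none
Why: iridium-hydride alkene transposition converts the 1-alkenylboronate into the (E)-allylboronate, which is trapped at once by the aldehyde in a chiral phosphoric acid-catalysed allylboration through a closed chair transition state, so that the E geometry sets C8/C9 anti, the acid together with the Felkin–Anh preference of the α-silyloxy aldehyde directs attack to the Re face (C9 R, anti to C10), and the γ-hydroxy ester then lactonises under acid catalysis.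

Step 7
Reactants: 11 pent-3-yn-1-ol
Product: 13 (3E)-4-iodopent-3-en-1-ol, via alkenylzirconocene 12 (not isolated)
Conditions: Cp2Zr(H)Cl (2.5 equiv), THF, rt to 40 °C; then I2, 0 °C
Reagents that add atoms: iodine, II
Why: hydrozirconation–iodination: syn addition of Zr–H with excess reagent should equilibrate zirconium to the less hindered methyl-bearing alkyne carbon, and iodinolysis with retention should give the (E)-2-iodoalkene.

Step 8
Reactants: 13 (3E)-4-iodopent-3-en-1-ol
Product: 14 (3E)-4-iodopent-3-enal
Conditions: Dess–Martin periodinane, CH2Cl2, 0 °C; used at once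
Reagents that add atoms: none
Why: Dess–Martin oxidation is fast and nearly neutral, so the β,γ-unsaturated aldehyde should not move into conjugation if it is used directly.

Step 9
Reactants: 10 (4S,5R)-5-[(3S,4R)-4,8-dimethylnona-1,7-dien-3-yl]-4-[(triethylsilyl)oxy]oxolan-2-one; 14 (3E)-4-iodopent-3-enal
Product: 16 (4S,5R)-5-[(3S,4R)-4,8-dimethylnona-1,7-dien-3-yl]-3-[(3E)-1-hydroxy-4-iodopent-3-en-1-yl]-4-[(triethylsilyl)oxy]oxolan-2-one (diastereomer mixture at C3 of the lactone and at the new carbinol), via lithium enolate 15 (not isolated)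
Conditions: lithium diisopropylamide, THF, −78 °C; then 14, −78 °C; NH4Cl quench
Reagents that add atoms: none
Why: lithium enolate aldol addition joins C1 to C2; at −78 °C addition should outrun proton transfer from the aldehyde and β-loss of the silyloxide, and the two new centres are removed in the next step.

Step 10
Reactants: 16 aldol adduct (diastereomer mixture)
Product: 18 (3E,4S,5R)-5-[(3S,4R)-4,8-dimethylnona-1,7-dien-3-yl]-3-[(3E)-4-iodopent-3-en-1-ylidene]-4-[(triethylsilyl)oxy]oxolan-2-one, via mesylate 17 (not isolated)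
Conditions: MeSO2Cl, Et3N, CH2Cl2, −20 °C; then DBU, −20 to 0 °C
Reagents that add atoms: none
Why: mesylation followed by E1cB elimination through the lactone enolate should give the thermodynamically preferred (E)-alkylidene lactone, in which C3 lies cis to C10 and trans to the carbonyl carbon, exactly the C1=C2 geometry of the target.

Step 11
Reactants: 18 (E)-alkylidene lactone
Product: 19 (2Z,5E)-2-[(1S,2R,3S,4R)-3-ethenyl-2-hydroxy-4,8-dimethyl-1-[(triethylsilyl)oxy]non-7-en-1-yl]-6-iodohepta-2,5-dien-1-ol
Conditions: i-Bu2AlH, CH2Cl2, −78 to −20 °C; aq. potassium sodium tartrate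
Reagents that add atoms: none
Why: i-Bu2AlH reduces the unsaturated lactone by 1,2-addition through the lactol to the allylic diol, unmasking C9–OH and the primary allylic alcohol without touching the vinyl iodide, the silyl ether or the alkenes.

Step 12
Reactants: 19 open-chain iodotriene diol
Product: 21 {(1Z,4E,8S,9R,10S)-9-hydroxy-5-methyl-8-[(2R)-6-methylhept-5-en-2-yl]-10-[(triethylsilyl)oxy]cyclodeca-1,4-dien-1-yl}methanol, via alkylborane 20 (not isolated)
Conditions: 9-BBN (excess), THF, 0 °C to rt; then slow addition to Pd(dppf)Cl2 (cat.), AsPh3, Cs2CO3, THF/DMF/H2O, 50 °C, about 2 mM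
Reagents that add atoms: none
Why: 9-BBN adds anti-Markovnikov and only to the monosubstituted C6=C7 alkene, giving a primary C6–B bond (the hydroxyls are held meanwhile as borinates); zerovalent palladium then inserts into the C5–I bond with retention, base-assisted transmetalation transfers the primary alkyl group, and reductive elimination forms C5–C6. The closest known reaction type is the intramolecular B-alkyl Suzuki–Miyaura macrocyclisation of an (E)-2-iodoalk-2-ene with a tethered B-alkyl-9-BBN. One ring is closed, the ten-membered carbocycle, by end-to-end C(sp3)–C(sp2) reductive elimination from an eleven-membered palladacycle. No stereocentre is created; the E geometry of C4=C5 is carried over from the vinyl iodide, and the Z geometry of C1=C2 set at the lactone stage already holds C3 and C10 cis so that both reacting arms lie on the same side. The step needs chemoselective hydroboration, ring closure over oligomerisation and coupling over β-hydride elimination; these should be secured by the steric demand of 9-BBN (three trisubstituted alkenes and the vinyl iodide stay inert), slow addition at high dilution, and the wide-bite-angle dppf ligand with AsPh3.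

Step 13
Reactants: 21 silylated macrocyclic diol
Product: 22 (1S,2R,3S,6E,9Z)-10-(hydroxymethyl)-6-methyl-3-[(2R)-6-methylhept-5-en-2-yl]cyclodeca-6,9-diene-1,2-diol
Conditions: Bu4NF, THF, 0 °C
Reagents that add atoms: none
Why: fluoride-mediated silyl ether cleavage, placed before acetylation so that any silyl migration during the basic coupling is of no consequence.

Step 14
Reactants: 22 macrocyclic triol
Product: 23 [(1Z,4E,8S,9R,10S)-9,10-dihydroxy-5-methyl-8-[(2R)-6-methylhept-5-en-2-yl]cyclodeca-1,4-dien-1-yl]methyl acetate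
Conditions: AcCl, 2,4,6-collidine, CH2Cl2, −78 °C
Reagents that add atoms: acetyl chloride, CC(Cl)=O
Why: kinetically controlled acylation with an acid chloride and a hindered pyridine base at low temperature should select the primary allylic hydroxyl over the two hindered secondary ones.

Compound list
1 | (R)-citronellal, (3R)-3,7-dimethyloct-6-enal | O=CC[C@H](C)CCC=C(C)C | starting material
2 | (4R)-4,8-dimethylnon-7-en-1-yne | C#CC[C@H](C)CCC=C(C)C | intermediate
3 | 2-[(1E,4R)-4,8-dimethylnona-1,7-dien-1-yl]-4,4,5,5-tetramethyl-1,3,2-dioxaborolane | CC1(C)OB(/C=C/C[C@H](C)CCC=C(C)C)OC1(C)C | intermediate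
4 | dimethyl (S)-malate, dimethyl (2S)-2-hydroxybutanedioate | COC(=O)C[C@H](O)C(=O)OC | starting material
5 | methyl (3S)-3,4-dihydroxybutanoate | COC(=O)C[C@H](O)CO | intermediate
6 | methyl (3S)-3,4-bis[(triethylsilyl)oxy]butanoate | COC(=O)C[C@H](O[Si](CC)(CC)CC)CO[Si](CC)(CC)CC | intermediate
7 | methyl (3S)-4-oxo-3-[(triethylsilyl)oxy]butanoate | COC(=O)C[C@H](O[Si](CC)(CC)CC)C=O | intermediate
8 | 2-[(2E,4R)-4,8-dimethylnona-2,7-dien-1-yl]-4,4,5,5-tetramethyl-1,3,2-dioxaborolane | CC1(C)OB(C/C=C/[C@H](C)CCC=C(C)C)OC1(C)C | intermediate (not isolated)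
9 | methyl (3S,4R,5S,6R)-5-ethenyl-4-hydroxy-6,10-dimethyl-3-[(triethylsilyl)oxy]undec-9-enoate | C=C[C@@H]([C@H](C)CCC=C(C)C)[C@@H](O)[C@@H](O[Si](CC)(CC)CC)CC(=O)OC | intermediate (not isolated)
10 | (4S,5R)-5-[(3S,4R)-4,8-dimethylnona-1,7-dien-3-yl]-4-[(triethylsilyl)oxy]oxolan-2-one | C=C[C@@H]([C@H](C)CCC=C(C)C)[C@H]1OC(=O)C[C@@H]1O[Si](CC)(CC)CC | intermediate
11 | pent-3-yn-1-ol | CC#CCCO | starting material
12 | (E)-alkenylzirconocene chloride from 11, zirconium on the methyl-bearing alkene carbon and cis to the new vinyl hydrogen, oxygen held as its chlorozirconocene alkoxide | C/C(=C\CCO[Zr](Cl)(C1C=CC=C1)C1C=CC=C1)[Zr](Cl)(C1C=CC=C1)C1C=CC=C1 | intermediate (not isolated)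
13 | (3E)-4-iodopent-3-en-1-ol | C/C(I)=C\CCO | intermediate
14 | (3E)-4-iodopent-3-enal | C/C(I)=C\CC=O | intermediate
15 | lithium enolate of lactone 10 | C=C[C@@H]([C@H](C)CCC=C(C)C)[C@H]1OC(O[Li])=C[C@@H]1O[Si](CC)(CC)CC | intermediate (not isolated)
16 | (4S,5R)-5-[(3S,4R)-4,8-dimethylnona-1,7-dien-3-yl]-3-[(3E)-1-hydroxy-4-iodopent-3-en-1-yl]-4-[(triethylsilyl)oxy]oxolan-2-one, diastereomer mixture at lactone C3 and at the new carbinol | C=C[C@@H]([C@H](C)CCC=C(C)C)[C@H]1OC(=O)C(C(O)C/C=C(\C)I)[C@@H]1O[Si](CC)(CC)CC | intermediate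
17 | methanesulfonate of aldol adduct 16 | C=C[C@@H]([C@H](C)CCC=C(C)C)[C@H]1OC(=O)C(C(OS(C)(=O)=O)C/C=C(\C)I)[C@@H]1O[Si](CC)(CC)CC | intermediate (not isolated)
18 | (3E,4S,5R)-5-[(3S,4R)-4,8-dimethylnona-1,7-dien-3-yl]-3-[(3E)-4-iodopent-3-en-1-ylidene]-4-[(triethylsilyl)oxy]oxolan-2-one | C=C[C@@H]([C@H](C)CCC=C(C)C)[C@H]1OC(=O)/C(=C/C/C=C(\C)I)[C@@H]1O[Si](CC)(CC)CC | intermediate
19 | (2Z,5E)-2-[(1S,2R,3S,4R)-3-ethenyl-2-hydroxy-4,8-dimethyl-1-[(triethylsilyl)oxy]non-7-en-1-yl]-6-iodohepta-2,5-dien-1-ol | C=C[C@@H]([C@H](C)CCC=C(C)C)[C@@H](O)[C@@H](O[Si](CC)(CC)CC)/C(CO)=C\C/C=C(\C)I | intermediate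
20 | B-alkyl-9-borabicyclo[3.3.1]nonane from hydroboration of the vinyl group of 19 (boron on C6), both hydroxyls held as O-(9-BBN) borinates | B1(CC[C@@H]([C@H](C)CCC=C(C)C)[C@@H](OB2C3CCCC2CCC3)[C@@H](O[Si](CC)(CC)CC)/C(COB2C3CCCC2CCC3)=C\C/C=C(\C)I)C2CCCC1CCC2 | intermediate (not isolated)
21 | {(1Z,4E,8S,9R,10S)-9-hydroxy-5-methyl-8-[(2R)-6-methylhept-5-en-2-yl]-10-[(triethylsilyl)oxy]cyclodeca-1,4-dien-1-yl}methanol | OC/C1=C/C/C=C(\C)CC[C@@H]([C@H](C)CCC=C(C)C)[C@@H](O)[C@H]1O[Si](CC)(CC)CC | intermediate
22 | (1S,2R,3S,6E,9Z)-10-(hydroxymethyl)-6-methyl-3-[(2R)-6-methylhept-5-en-2-yl]cyclodeca-6,9-diene-1,2-diol | OC/C1=C/C/C=C(\C)CC[C@@H]([C@H](C)CCC=C(C)C)[C@@H](O)[C@H]1O | intermediate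
23 | [(1Z,4E,8S,9R,10S)-9,10-dihydroxy-5-methyl-8-[(2R)-6-methylhept-5-en-2-yl]cyclodeca-1,4-dien-1-yl]methyl acetate | CC(=O)OC/C1=C/C/C=C(\C)CC[C@@H]([C@H](C)CCC=C(C)C)[C@@H](O)[C@H]1O | target

Total step count: 14. Longest linear sequence: 10 steps (from 4 through steps 3, 4, 5, 6, 9, 10, 11, 12, 13 and 14).

Steps most likely to fail

Step 12. The open chain may couple between molecules to dimers and oligomers, and the palladium-bound alkyl may be lost by β-hydride elimination or protodeboronation before the medium ring closes. The fallback forms the same C5–C6 bond by nickel-catalysed reductive cross-electrophile cyclisation. It sets out from diol 19. Silylation of both hydroxyls (Et3SiOTf, 2,6-lutidine) should give the tris(triethylsilyl) ether F1. Hydroboration with 9-BBN gives the B-alkyl-9-BBN F2, which is cleaved in the same flask with I2 and NaOMe to the primary iodide F3. Slow addition of F3 to NiBr2(dme), 4,4'-di-tert-butyl-2,2'-bipyridine and Mn powder in N,N-dimethylacetamide at high dilution should join the alkyl iodide to the vinyl iodide and give the tris-silylated macrocycle F4. Bu4NF then removes the three silyl groups, and the route is rejoined at triol 22.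

Step 6. Facial selectivity at the aldehyde may be poor in this triply stereodifferentiating allylboration, and the iridium hydride may move the double bond past the allyl stage toward C11 and erode that centre. The fallback separates the two events and uses a stoichiometric chiral boron reagent. It sets out from alkenylboronate 3. Isomerisation with [Ir(cod)2]BF4 and PCy3 without aldehyde, stopped early, gives allylboronate 8, here isolated. Diethanolamine converts 8 into the crystalline dioxazaborocane F5, which is purified and transesterified with (S,S)-diisopropyl tartrate (the enantiomer expected to be matched with the (S)-aldehyde for the anti diol) to the tartrate allylboronate F6. F6 should add to aldehyde 7 (PhMe, 4 Å sieves, −78 °C) under reagent control to give hydroxy ester 9, and acid-catalysed lactonisation rejoins the route at lactone 10.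

Step 10. The E1cB elimination may give an E/Z mixture, DBU may pull the skipped diene into conjugation through the acidic C3 hydrogens, and the silyloxy group may be lost by β-elimination; the preceding aldol may also suffer proton transfer to the enolisable aldehyde. The fallback is a Wittig olefination with a stabilised lactone ylide under neutral conditions, which replaces steps 9 and 10. It sets out from lactone 10. Enolate 15 (formed with LiN(SiMe3)2) is brominated with N-bromosuccinimide to the α-bromo lactone F7. PPh3 gives the phosphonium bromide F8, and Et3N gives the α-(triphenylphosphoranylidene) lactone F9. F9 and aldehyde 14 in CH2Cl2 should give the (E)-alkylidene lactone directly, rejoining the route at 18.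

Further compounds
F1 | step 12 | tris(triethylsilyl) ether of diol 19 | C=C[C@@H]([C@H](C)CCC=C(C)C)[C@@H](O[Si](CC)(CC)CC)[C@@H](O[Si](CC)(CC)CC)/C(CO[Si](CC)(CC)CC)=C\C/C=C(\C)I
F2 | step 12 | B-alkyl-9-borabicyclo[3.3.1]nonane from hydroboration of the vinyl group of F1 | B1(CC[C@@H]([C@H](C)CCC=C(C)C)[C@@H](O[Si](CC)(CC)CC)[C@@H](O[Si](CC)(CC)CC)/C(CO[Si](CC)(CC)CC)=C\C/C=C(\C)I)C2CCCC1CCC2
F3 | step 12 | primary alkyl iodide (iodine on C6) of the tris-silylated chain | ICC[C@@H]([C@H](C)CCC=C(C)C)[C@@H](O[Si](CC)(CC)CC)[C@@H](O[Si](CC)(CC)CC)/C(CO[Si](CC)(CC)CC)=C\C/C=C(\C)I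
F4 | step 12 | tris(triethylsilyl) ether of macrocyclic triol 22 | CC[Si](CC)(CC)OC/C1=C/C/C=C(\C)CC[C@@H]([C@H](C)CCC=C(C)C)[C@@H](O[Si](CC)(CC)CC)[C@H]1O[Si](CC)(CC)CC
F5 | step 6 | 2-[(2E,4R)-4,8-dimethylnona-2,7-dien-1-yl]-1,3,6,2-dioxazaborocane | C(/C=C/[C@H](C)CCC=C(C)C)B1OCCNCCO1
F6 | step 6 | diisopropyl (4S,5S)-2-[(2E,4R)-4,8-dimethylnona-2,7-dien-1-yl]-1,3,2-dioxaborolane-4,5-dicarboxylate | CC(C)OC(=O)[C@H]1OB(C/C=C/[C@H](C)CCC=C(C)C)O[C@@H]1C(=O)OC(C)C
F7 | step 10 | 3-bromo derivative of lactone 10 (mixture at C3) | C=C[C@@H]([C@H](C)CCC=C(C)C)[C@H]1OC(=O)C(Br)[C@@H]1O[Si](CC)(CC)CC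
F8 | step 10 | 3-(triphenylphosphonio) derivative of lactone 10, bromide salt | C=C[C@@H]([C@H](C)CCC=C(C)C)[C@H]1OC(=O)C([P+](c2ccccc2)(c2ccccc2)c2ccccc2)[C@@H]1O[Si](CC)(CC)CC.[Br-]
F9 | step 10 | 3-(triphenylphosphoranylidene) derivative of lactone 10 | C=C[C@@H]([C@H](C)CCC=C(C)C)[C@H]1OC(=O)C(=P(c2ccccc2)(c2ccccc2)c2ccccc2)[C@@H]1O[Si](CC)(CC)CC
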